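**Plan**

1. Locants: oxolane O1, C2 (4-hydroxyphenyl), C3 (2,4-dihydroxybenzoyl), C4 (side chain), C5 (2,4-dihydroxyphenyl); Cα is the diarylmethine carbon on C4, bound to C6 of the flavan.
2. Cuts, last bond first: Cα–C6(flavan) (Friedel–Crafts, C8 blocked by Br); C3–H back to a C3 allyl ester; O1–C5 and C2–C3 together, leaving 4-(benzyloxy)benzaldehyde and a donor–acceptor cyclopropane C3–C4–C5; the cyclopropane to an enone and a β-keto ester.
3. Forward: Wittig enone + keto ester → Michael adduct → cyclopropane → (3+2) annulation with the aldehyde closes the oxolane, the only ring to be built → ketone at Cα reduced, ester removed → flavan joined → one hydrogenolysis.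
4. Feature that allows the key step: O1 lies between two benzylic carbons and C3 bears the aroyl group, so C5 with its resorcinol ring is a cyclopropane donor carbon, C3 an acceptor carbon and O1=C2–aryl an aldehyde; the cis relation of the C4 and C5 substituents, the less stable one, is what inversion at the donor carbon of a trans-cyclopropane gives.
5. Stereochemistry: C5 by an organocatalytic Michael addition, C4 trans to it on ring closure, C5 inverted and C2 set cis to C5 in the annulation, C3 by equilibration, Cα by 1,2-induction from the ring, flavan from (−)-epiafzelechin by C2 epimerisation.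
6. Protecting groups serve the plan: benzyl carbonates on the donor ring keep its ring opening SN2-like, and all benzyl-type groups and the bromine fall in the last step.

Key step: step 7

Remark: read from the SMILES, the flavan unit is (2S,3R) (ent-afzelechin); this is taken as intended and is reached from commercial (−)-epiafzelechin (2R,3R) by epimerisation at C2.

**Route**

Step 1
Reactants: 1 2,4-dihydroxybenzaldehyde
Product: 2 2,4-bis[(benzyloxycarbonyl)oxy]benzaldehyde
Conditions: CbzCl (2.3 equiv), Et3N, DMAP (cat.), CH2Cl2, 0 °C to rt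
Reagents that add atoms: benzyl chloroformate, O=C(Cl)OCc1ccccc1
Why: O-acylation of both phenols with a chloroformate gives aryl benzyl carbonates, which fall to hydrogenolysis at the end and meanwhile turn the resorcinol ring from a dialkoxyphenyl-type into a phenyl-type donor, as step 7 requires.

Step 2
Reactants: 3 2-bromo-1-[4-(benzyloxy)phenyl]ethan-1-one
Product: 5 1-[4-(benzyloxy)phenyl]-2-(triphenyl-λ5-phosphanylidene)ethan-1-one, via phosphonium bromide 4 (not isolated)
Conditions: PPh3, CH2Cl2, rt; then 2 M aq. NaOH, rt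
Reagents that add atoms: triphenylphosphine, c1ccc(cc1)P(c1ccccc1)c1ccccc1
Why: SN2 quaternisation of the phosphine by the phenacyl bromide and deprotonation give the stabilised acyl ylide needed for a base-free olefination.

Step 3
Reactants: 2 2,4-bis[(benzyloxycarbonyl)oxy]benzaldehyde; 5 1-[4-(benzyloxy)phenyl]-2-(triphenyl-λ5-phosphanylidene)ethan-1-one
Product: 6 (E)-1-[4-(benzyloxy)phenyl]-3-{2,4-bis[(benzyloxycarbonyl)oxy]phenyl}prop-2-en-1-one
Conditions: toluene, 90 °C
Reagents that add atoms: none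
Why: Wittig olefination with a stabilised ylide should give the (E)-enone under neutral conditions that the aryl carbonates tolerate, which a base-mediated Claisen–Schmidt condensation would not.

Step 4
Reactants: 7 1-[2,4-bis(benzyloxy)phenyl]ethan-1-one
Product: 8 allyl 3-[2,4-bis(benzyloxy)phenyl]-3-oxopropanoate
Conditions: NaH (2.2 equiv), diallyl carbonate (3 equiv), THF, reflux; AcOH quench
Reagents that add atoms: diallyl carbonate, C=CCOC(=O)OCC=C
Why: Claisen-type C-acylation of the methyl ketone enolate by a dialkyl carbonate gives the β-keto ester, whose allyl ester is the traceless second acceptor that step 9 removes under neutral conditions.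

Step 5
Reactants: 6 (E)-1-[4-(benzyloxy)phenyl]-3-{2,4-bis[(benzyloxycarbonyl)oxy]phenyl}prop-2-en-1-one; 8 allyl 3-[2,4-bis(benzyloxy)phenyl]-3-oxopropanoate
Product: 9 allyl (3S)-2-[2,4-bis(benzyloxy)benzoyl]-5-[4-(benzyloxy)phenyl]-3-{2,4-bis[(benzyloxycarbonyl)oxy]phenyl}-5-oxopentanoate (C2 epimers)
Conditions: cinchona-derived thiourea–tertiary amine catalyst (10 mol%), toluene, rt
Reagents that add atoms: none
Why: Bifunctional-organocatalyst Michael addition of a β-keto ester to a chalcone-type enone, in which the catalyst (the pseudoenantiomer that gives the (S) adduct being chosen) sets the benzylic centre, the later C5, while the keto ester carbon is a mixture that step 6 erases.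

Step 6
Reactants: 9 allyl (3S)-2-[2,4-bis(benzyloxy)benzoyl]-5-[4-(benzyloxy)phenyl]-3-{2,4-bis[(benzyloxycarbonyl)oxy]phenyl}-5-oxopentanoate
Product: 11 allyl 1-[2,4-bis(benzyloxy)benzoyl]-2-[4-(benzyloxy)benzoyl]-3-{2,4-bis[(benzyloxycarbonyl)oxy]phenyl}cyclopropane-1-carboxylate (aroyl on C2 trans to aryl on C3; C1 epimers), via iodo keto ester 10 (not isolated)
Conditions: I2 (1.2 equiv), Cs2CO3 (2.5 equiv), MeCN, 0 °C to rt
Reagents that add atoms: none
Why: α-Iodination of the 1,3-dicarbonyl carbon followed by 3-exo-tet displacement by the ketone enolate (oxidative cyclopropanation of a Michael adduct) should place the aroyl group trans to the aryl group to avoid eclipsing in the ring-closing transition state, the benzylic centre being untouched.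

Step 7
Reactants: 11 allyl 1-[2,4-bis(benzyloxy)benzoyl]-2-[4-(benzyloxy)benzoyl]-3-{2,4-bis[(benzyloxycarbonyl)oxy]phenyl}cyclopropane-1-carboxylate; 12 4-(benzyloxy)benzaldehyde
Product: 13 allyl 3-[2,4-bis(benzyloxy)benzoyl]-4-[4-(benzyloxy)benzoyl]-2-[4-(benzyloxy)phenyl]-5-{2,4-bis[(benzyloxycarbonyl)oxy]phenyl}oxolane-3-carboxylate (aryl groups on C2 and C5 and aroyl group on C4 all cis; C3 epimers)
Conditions: Sn(OTf)2 (10 mol%), 12 (3 equiv), 4 Å MS, CH2Cl2, rt
Reagents that add atoms: none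
Why: Sn(OTf)2 chelates the geminal keto ester at C3 and polarises the C3–C5 bond; the aldehyde oxygen opens the ring at the aryl-bearing C5 from the rear (tight ion pair, SN2-like) and the tin enolate then adds to the aryl-substituted oxocarbenium ion, a formal (3+2) annulation. The closest known reaction type is the Lewis-acid-catalysed annulation of aldehydes with 2-arylcyclopropane-1,1-dicarbonyl compounds, 3-aroyl-substituted ones included, which gives 2,5-cis-tetrahydrofurans with inversion at the donor carbon. The oxolane is the only ring closed: O1–C5 forms with release of the cyclopropane strain and C2–C3 by enolate attack on the C2=O1+ unit (five-membered, endo at the oxocarbenium ion, exo at the enolate). C5 is set by inversion, which turns the trans relation of aroyl (C4) and aryl (C5) in 11 into the cis relation of the target; C4 is a spectator and keeps its configuration; C2 should be set cis to C5 by the envelope transition state with both aryl groups pseudo-equatorial; C3 is a transient quaternary centre removed in step 9. The step needs C3–C5 and not C4–C5 cleavage, secured by bidentate activation of the 1,1-dicarbonyl carbon only; it needs substitution rather than ionisation (no Cloke–Wilson closure to a dihydrofuran, no epimerisation at C5), secured by the two aryl carbonates and the acyl group on C4; and it needs the aldehyde rather than a ring ketone as the 2π partner, secured by the much lower nucleophilicity of ketones.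

Step 8
Reactants: 13 allyl 3-[2,4-bis(benzyloxy)benzoyl]-4-[4-(benzyloxy)benzoyl]-2-[4-(benzyloxy)phenyl]-5-{2,4-bis[(benzyloxycarbonyl)oxy]phenyl}oxolane-3-carboxylate
Product: 15 allyl 4-{acetoxy[4-(benzyloxy)phenyl]methyl}-3-[2,4-bis(benzyloxy)benzoyl]-2-[4-(benzyloxy)phenyl]-5-{2,4-bis[(benzyloxycarbonyl)oxy]phenyl}oxolane-3-carboxylate (acetate carbon epimers), via carbinol 14 (not isolated)
Conditions: NaBH4, CeCl3·7H2O, THF–MeOH, −40 °C; acetone quench, evaporation; then Ac2O, pyridine, DMAP (cat.), CH2Cl2, 0 °C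
Reagents that add atoms: acetic anhydride, CC(=O)OC(C)=O
Why: Luche-type hydride reduction should pick the 4-benzyloxyphenyl ketone over the ketone on the quaternary carbon, the ester and the carbonates, and acetylation blocks lactonisation and installs the leaving group; the carbinol configuration is irrelevant because this carbon is ionised in step 13.

Step 9
Reactants: 15 allyl 4-{acetoxy[4-(benzyloxy)phenyl]methyl}-3-[2,4-bis(benzyloxy)benzoyl]-2-[4-(benzyloxy)phenyl]-5-{2,4-bis[(benzyloxycarbonyl)oxy]phenyl}oxolane-3-carboxylate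
Product: 17 [2,4-bis(benzyloxy)phenyl]{4-{acetoxy[4-(benzyloxy)phenyl]methyl}-2-[4-(benzyloxy)phenyl]-5-{2,4-bis[(benzyloxycarbonyl)oxy]phenyl}oxolan-3-yl}methanone (2,3-trans, 3,4-trans, 4,5-cis), via keto acid 16 (not isolated)
Conditions: Pd(PPh3)4 (5 mol%), HCO2H, Et3N, THF, rt; then DBU (0.1 equiv), rt
Reagents that add atoms: none
Why: Tsuji Pd(0)/formate deallylation of the allyl β-keto ester gives the β-keto acid, which loses CO2, and DBU then equilibrates the α-centre C3 to the epimer with the aroyl group trans to both flanking substituents, the only arrangement free of a cis-1,2 interaction at C3.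

Step 10
Reactants: 18 (−)-epiafzelechin, (2R,3R)-2-(4-hydroxyphenyl)chromane-3,5,7-triol
Product: 19 (−)-afzelechin, (2S,3R)-2-(4-hydroxyphenyl)chromane-3,5,7-triol
Conditions: aq. phosphate buffer (pH 8), 100 °C, Ar, sealed tube; reversed-phase separation, recovered 18 recycled
Reagents that add atoms: none
Why: Thermal C2 epimerisation of a flavan-3-ol with a 4'-hydroxyphenyl B ring proceeds by reversible opening of the pyran at O1–C2 to a p-quinone methide, C3 is untouched, and the trans epimer is separated from the equilibrium mixture.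

Step 11
Reactants: 19 (−)-afzelechin
Product: 20 (2S,3R)-3,5,7-tris(benzyloxy)-2-[4-(benzyloxy)phenyl]chromane
Conditions: NaH (4.5 equiv), BnBr (4.5 equiv), Bu4NI (cat.), DMF, 0 °C to rt
Reagents that add atoms: benzyl bromide, BrCc1ccccc1
Why: Williamson etherification of the three phenols and the secondary alcohol gives one type of protecting group, removable by hydrogenolysis and inert to the Lewis acid of step 13.

Step 12
Reactants: 20 (2S,3R)-3,5,7-tris(benzyloxy)-2-[4-(benzyloxy)phenyl]chromane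
Product: 21 (2S,3R)-3,5,7-tris(benzyloxy)-2-[4-(benzyloxy)phenyl]-8-bromochromane
Conditions: NBS (1.0 equiv), CH2Cl2, −78 to −20 °C
Reagents that add atoms: N-bromosuccinimide, O=C1CCC(=O)N1Br
Why: Electrophilic aromatic bromination of per-O-benzylated flavan-3-ols takes place at C8 first, so the bromine blocks the position that would otherwise outcompete C6 in step 13.

Step 13
Reactants: 17 [2,4-bis(benzyloxy)phenyl]{4-{acetoxy[4-(benzyloxy)phenyl]methyl}-2-[4-(benzyloxy)phenyl]-5-{2,4-bis[(benzyloxycarbonyl)oxy]phenyl}oxolan-3-yl}methanone; 21 (2S,3R)-3,5,7-tris(benzyloxy)-2-[4-(benzyloxy)phenyl]-8-bromochromane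
Product: 22 [2,4-bis(benzyloxy)phenyl][(2R,3R,4R,5S)-2-[4-(benzyloxy)phenyl]-5-{2,4-bis[(benzyloxycarbonyl)oxy]phenyl}-4-{(S)-[4-(benzyloxy)phenyl][(2S,3R)-3,5,7-tris(benzyloxy)-2-[4-(benzyloxy)phenyl]-8-bromochroman-6-yl]methyl}oxolan-3-yl]methanone
Conditions: TMSOTf (0.2 equiv), 21 (1.3 equiv), 4 Å MS, CH2Cl2, −78 to −40 °C
Reagents that add atoms: none
Why: Friedel–Crafts alkylation through the 4-benzyloxybenzylic cation: C6 is the only free nucleophilic position of the A ring, and with the C4–H bond in the plane of the cation (1,3-allylic strain) the arene should enter anti to the 5-aryl group that is cis to the side chain, on the side where C3 carries only H, which gives the (S) diarylmethine centre.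

Step 14
Reactants: 22 fully protected 8-bromo precursor
Product: 23 (2,4-dihydroxyphenyl)[(2R,3R,4R,5S)-5-(2,4-dihydroxyphenyl)-2-(4-hydroxyphenyl)-4-{(S)-(4-hydroxyphenyl)[(2S,3R)-3,5,7-trihydroxy-2-(4-hydroxyphenyl)chroman-6-yl]methyl}oxolan-3-yl]methanone (CNP0251055.1)
Conditions: H2 (1 atm), Pd(OH)2/C, Et3N (3 equiv), THF–EtOAc, rt
Reagents that add atoms: none
Why: Catalytic hydrogenolysis removes eight benzyl ethers and two benzyl carbonates (with loss of CO2) and reduces the aryl bromide, while the cyclic benzylic ethers and the hydrogen-bonded 2-hydroxyaryl ketone should survive a short, amine-buffered exposure, and no stereocentre is touched.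

**Compound list**

1 | 2,4-dihydroxybenzaldehyde | O=Cc1ccc(O)cc1O | starting material
2 | 2,4-bis[(benzyloxycarbonyl)oxy]benzaldehyde | O=Cc1ccc(OC(=O)OCc2ccccc2)cc1OC(=O)OCc1ccccc1 | intermediate
3 | 2-bromo-1-[4-(benzyloxy)phenyl]ethan-1-one | O=C(CBr)c1ccc(OCc2ccccc2)cc1 | starting material
4 | {2-[4-(benzyloxy)phenyl]-2-oxoethyl}triphenylphosphonium bromide | O=C(C[P+](c1ccccc1)(c1ccccc1)c1ccccc1)c1ccc(OCc2ccccc2)cc1.[Br-] | intermediate
5 | 1-[4-(benzyloxy)phenyl]-2-(triphenyl-λ5-phosphanylidene)ethan-1-one | O=C(C=P(c1ccccc1)(c1ccccc1)c1ccccc1)c1ccc(OCc2ccccc2)cc1 | intermediate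
6 | (E)-1-[4-(benzyloxy)phenyl]-3-{2,4-bis[(benzyloxycarbonyl)oxy]phenyl}prop-2-en-1-one | O=C(/C=C/c1ccc(OC(=O)OCc2ccccc2)cc1OC(=O)OCc1ccccc1)c1ccc(OCc2ccccc2)cc1 | intermediate
7 | 1-[2,4-bis(benzyloxy)phenyl]ethan-1-one | CC(=O)c1ccc(OCc2ccccc2)cc1OCc1ccccc1 | starting material
8 | allyl 3-[2,4-bis(benzyloxy)phenyl]-3-oxopropanoate | C=CCOC(=O)CC(=O)c1ccc(OCc2ccccc2)cc1OCc1ccccc1 | intermediate
9 | allyl (3S)-2-[2,4-bis(benzyloxy)benzoyl]-5-[4-(benzyloxy)phenyl]-3-{2,4-bis[(benzyloxycarbonyl)oxy]phenyl}-5-oxopentanoate (C2 not defined) | O=C(c1ccc(OCc2ccccc2)cc1)C[C@H](c1ccc(OC(=O)OCc2ccccc2)cc1OC(=O)OCc1ccccc1)C(C(=O)OCC=C)C(=O)c1ccc(OCc2ccccc2)cc1OCc1ccccc1 | intermediate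
10 | 2-iodo derivative of 9 | O=C(c1ccc(OCc2ccccc2)cc1)C[C@H](c1ccc(OC(=O)OCc2ccccc2)cc1OC(=O)OCc1ccccc1)C(I)(C(=O)OCC=C)C(=O)c1ccc(OCc2ccccc2)cc1OCc1ccccc1 | intermediate
11 | allyl 1-[2,4-bis(benzyloxy)benzoyl]-2-[4-(benzyloxy)benzoyl]-3-{2,4-bis[(benzyloxycarbonyl)oxy]phenyl}cyclopropane-1-carboxylate, 2,3-trans (C1 not defined) | C=CCOC(=O)C1(C(=O)c2ccc(OCc3ccccc3)cc2OCc2ccccc2)[C@@H](C(=O)c2ccc(OCc3ccccc3)cc2)[C@@H]1c1ccc(OC(=O)OCc2ccccc2)cc1OC(=O)OCc1ccccc1 | intermediate
12 | 4-(benzyloxy)benzaldehyde | O=Cc1ccc(OCc2ccccc2)cc1 | starting material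
13 | allyl 3-[2,4-bis(benzyloxy)benzoyl]-4-[4-(benzyloxy)benzoyl]-2-[4-(benzyloxy)phenyl]-5-{2,4-bis[(benzyloxycarbonyl)oxy]phenyl}oxolane-3-carboxylate, 2,5-cis, 4,5-cis (C3 not defined) | C=CCOC(=O)C1(C(=O)c2ccc(OCc3ccccc3)cc2OCc2ccccc2)[C@@H](C(=O)c2ccc(OCc3ccccc3)cc2)[C@@H](c2ccc(OC(=O)OCc3ccccc3)cc2OC(=O)OCc2ccccc2)O[C@H]1c1ccc(OCc2ccccc2)cc1 | intermediate
14 | 4-{[4-(benzyloxy)phenyl](hydroxy)methyl} analogue of 13 (carbinol carbon not defined) | C=CCOC(=O)C1(C(=O)c2ccc(OCc3ccccc3)cc2OCc2ccccc2)[C@@H](C(O)c2ccc(OCc3ccccc3)cc2)[C@@H](c2ccc(OC(=O)OCc3ccccc3)cc2OC(=O)OCc2ccccc2)O[C@H]1c1ccc(OCc2ccccc2)cc1 | intermediate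
15 | allyl 4-{acetoxy[4-(benzyloxy)phenyl]methyl}-3-[2,4-bis(benzyloxy)benzoyl]-2-[4-(benzyloxy)phenyl]-5-{2,4-bis[(benzyloxycarbonyl)oxy]phenyl}oxolane-3-carboxylate (C3 and acetate carbon not defined) | C=CCOC(=O)C1(C(=O)c2ccc(OCc3ccccc3)cc2OCc2ccccc2)[C@@H](C(OC(C)=O)c2ccc(OCc3ccccc3)cc2)[C@@H](c2ccc(OC(=O)OCc3ccccc3)cc2OC(=O)OCc2ccccc2)O[C@H]1c1ccc(OCc2ccccc2)cc1 | intermediate
16 | 3-carboxylic acid corresponding to 15 | OC(=O)C1(C(=O)c2ccc(OCc3ccccc3)cc2OCc2ccccc2)[C@@H](C(OC(C)=O)c2ccc(OCc3ccccc3)cc2)[C@@H](c2ccc(OC(=O)OCc3ccccc3)cc2OC(=O)OCc2ccccc2)O[C@H]1c1ccc(OCc2ccccc2)cc1 | intermediate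
17 | [2,4-bis(benzyloxy)phenyl]{4-{acetoxy[4-(benzyloxy)phenyl]methyl}-2-[4-(benzyloxy)phenyl]-5-{2,4-bis[(benzyloxycarbonyl)oxy]phenyl}oxolan-3-yl}methanone, ring configured as in 23 (acetate carbon not defined) | O=C(c1ccc(OCc2ccccc2)cc1OCc1ccccc1)[C@@H]1[C@@H](C(OC(C)=O)c2ccc(OCc3ccccc3)cc2)[C@@H](c2ccc(OC(=O)OCc3ccccc3)cc2OC(=O)OCc2ccccc2)O[C@H]1c1ccc(OCc2ccccc2)cc1 | intermediate
18 | (−)-epiafzelechin, (2R,3R)-2-(4-hydroxyphenyl)chromane-3,5,7-triol | Oc1cc2c(c(O)c1)C[C@@H](O)[C@@H](c1ccc(O)cc1)O2 | starting material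
19 | (−)-afzelechin, (2S,3R)-2-(4-hydroxyphenyl)chromane-3,5,7-triol | Oc1cc2c(c(O)c1)C[C@@H](O)[C@H](c1ccc(O)cc1)O2 | intermediate
20 | (2S,3R)-3,5,7-tris(benzyloxy)-2-[4-(benzyloxy)phenyl]chromane | c1ccccc1COc1cc2c(c(OCc3ccccc3)c1)C[C@@H](OCc1ccccc1)[C@H](c1ccc(OCc3ccccc3)cc1)O2 | intermediate
21 | (2S,3R)-3,5,7-tris(benzyloxy)-2-[4-(benzyloxy)phenyl]-8-bromochromane | c1ccccc1COc1c(Br)c2c(c(OCc3ccccc3)c1)C[C@@H](OCc1ccccc1)[C@H](c1ccc(OCc3ccccc3)cc1)O2 | intermediate
22 | [2,4-bis(benzyloxy)phenyl][(2R,3R,4R,5S)-2-[4-(benzyloxy)phenyl]-5-{2,4-bis[(benzyloxycarbonyl)oxy]phenyl}-4-{(S)-[4-(benzyloxy)phenyl][(2S,3R)-3,5,7-tris(benzyloxy)-2-[4-(benzyloxy)phenyl]-8-bromochroman-6-yl]methyl}oxolan-3-yl]methanone | O=C(c1ccc(OCc2ccccc2)cc1OCc1ccccc1)[C@@H]1[C@@H]([C@@H](c2ccc(OCc3ccccc3)cc2)c2c(OCc3ccccc3)c(Br)c3c(c2OCc2ccccc2)C[C@@H](OCc2ccccc2)[C@H](c2ccc(OCc4ccccc4)cc2)O3)[C@@H](c2ccc(OC(=O)OCc3ccccc3)cc2OC(=O)OCc2ccccc2)O[C@H]1c1ccc(OCc2ccccc2)cc1 | intermediate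
23 | (2,4-dihydroxyphenyl)[(2R,3R,4R,5S)-5-(2,4-dihydroxyphenyl)-2-(4-hydroxyphenyl)-4-{(S)-(4-hydroxyphenyl)[(2S,3R)-3,5,7-trihydroxy-2-(4-hydroxyphenyl)chroman-6-yl]methyl}oxolan-3-yl]methanone | O=C(c1ccc(O)cc1O)[C@@H]1[C@@H]([C@@H](c2ccc(O)cc2)c2c(O)cc3c(c2O)C[C@@H](O)[C@H](c2ccc(O)cc2)O3)[C@@H](c2ccc(O)cc2O)O[C@H]1c1ccc(O)cc1 | target

**Totals and risks**

Total step count: 14. Longest linear sequence: 9 steps (1, 3, 5, 6, 7, 8, 9, 13, 14).

Steps most likely to fail:

1. Step 7. The cyclopropane may ionise instead of being substituted, which would lead to closure of the zwitterion on a ketone oxygen (dihydrofuran) or to loss of the inversion at C5; the hindered, trisubstituted ring may also react too slowly, so that enolisation epimerises C4. Fallback: the two bonds would be made one after the other. Cyclopropane 11 would be opened at the aryl-bearing carbon by 4-(benzyloxy)benzyl alcohol under Lewis acid catalysis (SN2-type alcoholysis of a donor–acceptor cyclopropane, inversion) to give allyl 2-[2,4-bis(benzyloxy)benzoyl]-3-[4-(benzyloxy)benzoyl]-4-{[4-(benzyloxy)benzyl]oxy}-4-{2,4-bis[(benzyloxycarbonyl)oxy]phenyl}butanoate F1. F1 would then be cyclised with DDQ: oxidative C–H cleavage of the p-alkoxybenzyl ether gives the same oxocarbenium ion, which the 1,3-dicarbonyl enol traps. The carbonate-bearing benzylic C–H is too electron-poor to be oxidised. This comes back to the route at 13.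

2. Step 13. Arene attack may show poor facial selectivity at the cation, or the cation may be lost by elimination towards C4 (which would also scramble C4), or the hindered, bromine-deactivated C6 may react too slowly. Fallback: the bond would be made under catalyst control without a free cation. Acetate 17 would be converted with HCl into the benzylic chloride F2, and bromide 21 would be iodinated at C6 (NIS) to the 8-bromo-6-iodochromane F3. F2 and F3 would be joined by an enantioconvergent nickel-catalysed reductive cross-coupling of a secondary benzylic chloride with an aryl iodide (chiral bis(oxazoline)-type ligand, Mn), in which the ligand sets the diarylmethine centre and the C–I bond reacts before C–Br. The product is 22.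

3. Step 6. The ketone enolate may close on oxygen instead of carbon (dihydrofuran), or attack the neighbouring aryl carbonate, while the iodinated adduct waits for ring closure. Fallback: the halogen would be placed on the nucleophile before the conjugate addition. Keto ester 8 would be brominated (NBS) to allyl 2-bromo-3-[2,4-bis(benzyloxy)phenyl]-3-oxopropanoate F4. F4 and enone 6 would be joined in a Michael-initiated ring closure under a chiral phase-transfer catalyst (solid K2CO3, toluene), in which the ion-paired catalyst sets the benzylic centre and the enolate is consumed by 3-exo-tet displacement of bromide as soon as it forms. This bypasses 9 and 10 and comes back to the route at 11.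

**Further compounds**

F1 | step 7 | allyl 2-[2,4-bis(benzyloxy)benzoyl]-3-[4-(benzyloxy)benzoyl]-4-{[4-(benzyloxy)benzyl]oxy}-4-{2,4-bis[(benzyloxycarbonyl)oxy]phenyl}butanoate (C2 not defined) | c1ccccc1COc1ccc(CO[C@H](c2ccc(OC(=O)OCc3ccccc3)cc2OC(=O)OCc2ccccc2)[C@H](C(=O)c2ccc(OCc3ccccc3)cc2)C(C(=O)OCC=C)C(=O)c2ccc(OCc3ccccc3)cc2OCc2ccccc2)cc1
F2 | step 13 | [2,4-bis(benzyloxy)phenyl]{4-{chloro[4-(benzyloxy)phenyl]methyl}-2-[4-(benzyloxy)phenyl]-5-{2,4-bis[(benzyloxycarbonyl)oxy]phenyl}oxolan-3-yl}methanone (chloride carbon not defined) | O=C(c1ccc(OCc2ccccc2)cc1OCc1ccccc1)[C@@H]1[C@@H](C(Cl)c2ccc(OCc3ccccc3)cc2)[C@@H](c2ccc(OC(=O)OCc3ccccc3)cc2OC(=O)OCc2ccccc2)O[C@H]1c1ccc(OCc2ccccc2)cc1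
F3 | step 13 | (2S,3R)-3,5,7-tris(benzyloxy)-2-[4-(benzyloxy)phenyl]-8-bromo-6-iodochromane | c1ccccc1COc1c(Br)c2c(c(OCc3ccccc3)c1I)C[C@@H](OCc1ccccc1)[C@H](c1ccc(OCc3ccccc3)cc1)O2
F4 | step 6 | allyl 2-bromo-3-[2,4-bis(benzyloxy)phenyl]-3-oxopropanoate | C=CCOC(=O)C(Br)C(=O)c1ccc(OCc2ccccc2)cc1OCc1ccccc1
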